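Find how much target this flask holds at 15 s, and how much starting material has gone by then.

    reagent in the reaction phase ⇌ reagent in the second phase, rate k1*([reagent in the reaction phase] - [reagent in the second phase]/K1) per volume of the first phase (K1 = 0.50, k1 = 0.0876 s⁻¹)
    starting material + reagent in the reaction phase → target (k2 = 31.1 M⁻¹ s⁻¹)
    reagent in the reaction phase + target → over-reacted product (k3 = 71.8 M⁻¹ s⁻¹)
    reagent in the reaction phase → decomposed reagent (k4 = 0.239 s⁻¹)
    starting material ⇌ dormant form (K5 = 0.61, k5 = 0.0277 s⁻¹)

starting material 2.0 mM; reagent in the second phase 2.20 mM; time 15 s; volume of the second phase over the first 0.50

1. how much target there is at 15 s, in percent of the starting material charged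
2. part of the starting material charged that has reacted at 15 s

- in the second phase: reagent in the second phase; everything else is in the first
- charges count per volume of the first phase; a concentration in a rate is the amount of a species over the volume of its own phase; every rate counts per litre of the first phase
- what has gone from starting material into another species counts as reacted, even if it can come back
- run time (flask): 15 s

Two numbers seem to quarrel here. The reagent charge is 1.10 equivalents, more than the starting material, yet at the charge a molecule of it in the reaction phase is more likely to decompose than to be caught by starting material.

Follow one molecule into the reaction phase. Starting material catches it at 0.0622 s⁻¹ at the charge, while decomposition takes it at 0.239 s⁻¹, faster. Passage back to the second phase delays it and consumes none of it. So its chance of ending on starting material is capture over capture plus decomposition, 0.207; call this the fork share. Multiply by the equivalents: 22.7 % of the starting material, if [starting material] stayed at its charge.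

It falls, though. Reagent leaves the second phase in about 2.85 s and lasts about 3.32 s after that, so the mean molecule reaches its fork near 6.17 s. For that moment reckon the dormant form, relaxing with a half-life of 9.48 s, at 13.8 %. Take off half the reagent route as well, which leaves 74.9 % and a fork share of 0.163. That gives 17.9 % through the reagent. Target competes for reagent with a selectivity factor of 2.31; at a mean target of half that amount, reckon 27.7 % of it as going on to over-reacted product. Commit to 13.0 % target, and, with the dormant form at 15 s, 38.6 % reacted.

The forecast says 12.7 % (10.5 % to 15 %) and 38 % (34 % to 42 %), with the reagent “mostly lost to decomposition”.

The simulation gives 13.0 % target and 38.8 % reacted.

Watch the decomposed reagent. In the flask at 15.0 s it stands at 1.60 mM against 0.332 mM of target and over-reacted product together, a fork share of 0.172 read from the contents against the 0.163 reckoned. For the neighbour flask with 0.50 mM of starting material, a quarter of this charge, the same reckoning gives a fork share of 0.0611 at its charge and 0.0452 at the mean molecule's fork; at 15.0 s its contents read 0.0484, with 1.83 mM decomposed reagent and 14.0 % target.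

Its constants are invented; the result is computed.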